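**Strategy.** Everything rests on the C2–C1' bond that links dihydropyranone ring C to aryl ring B. C2 is the β-carbon of the C4 ketone and carries O1, so a flat 5,7-dibenzyloxychromone can be dearomatised by rhodium-catalysed enantioselective 1,4-arylation: one operation unites both halves and sets the only stereocentre (2S). The aryl donor is a pinacol boronate at C1' of a protected 8-aryl-luteolin, its hindered C2'–C8'' biaryl bond made by Suzuki coupling of 8-iodoluteolin tetrabenzyl ether with a 5-chloro-benzodioxol-4-ylboronic acid, the chlorine then being exchanged for boron. Global hydrogenolysis releases all eight hydroxyl groups.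

Key step: step 9

Assumption: the C2'–C8'' biaryl axis carries four ortho substituents and may be configurationally stable; the target is defined only at C2, so the axis is left uncontrolled and any atropisomers of 13–16 are carried together.

**Route**

Step 1
Reactants: 1 1-(2,4,6-trihydroxyphenyl)ethanone
Product: 2 1-[2,4-bis(benzyloxy)-6-hydroxyphenyl]ethanone
Conditions: BnBr (2.2 equiv), K2CO3, acetone, reflux
Reagents that add atoms: benzyl bromide BrCc1ccccc1
Why: Williamson etherification in which the one hydroxyl hydrogen-bonded to the acetyl carbonyl is the least reactive, so two equivalents of benzyl bromide should leave exactly that phenol free.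

Step 2
Reactants: 2 1-[2,4-bis(benzyloxy)-6-hydroxyphenyl]ethanone
Product: 4 5,7-bis(benzyloxy)-4H-chromen-4-one, via enaminone 3 (not isolated)
Conditions: Me2NCH(OMe)2, toluene, 100 °C; then conc. HCl, CH2Cl2, 40 °C
Reagents that add atoms: N,N-dimethylformamide dimethyl acetal COC(OC)N(C)C
Why: Enaminone route to chromones: condensation of the methyl ketone with the amide acetal gives the enaminone, and acid-promoted addition of the phenol with loss of dimethylamine closes the pyranone ring.

Step 3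
Reactants: 5 luteolin (2-(3,4-dihydroxyphenyl)-5,7-dihydroxy-4H-chromen-4-one)
Product: 6 5,7-bis(benzyloxy)-2-[3,4-bis(benzyloxy)phenyl]-4H-chromen-4-one
Conditions: BnBr (6 equiv), K2CO3, n-Bu4NI (cat.), DMF, 80 °C
Reagents that add atoms: benzyl bromide BrCc1ccccc1
Why: Exhaustive Williamson benzylation, in which excess reagent and heating are needed only for the chelated 5-OH.

Step 4
Reactants: 6 5,7-bis(benzyloxy)-2-[3,4-bis(benzyloxy)phenyl]-4H-chromen-4-one
Product: 7 5,7-bis(benzyloxy)-2-[3,4-bis(benzyloxy)phenyl]-8-iodo-4H-chromen-4-one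
Conditions: I2 (1.1 equiv), AgOCOCF3 (1.1 equiv), CH2Cl2, 0 °C to rt
Reagents that add atoms: iodine II
Why: Electrophilic aromatic iodination with silver-activated iodine, directed to C8 because in 5,7-dialkoxyflavones this position (ortho to O1 and the 7-alkoxy group, para to the 5-alkoxy group) is the most nucleophilic, while the enone-deactivated dialkoxyphenyl ring is left alone.

Step 5
Reactants: 8 4-chlorobenzene-1,2-diol
Product: 9 5-chloro-2,2-diphenyl-1,3-benzodioxole
Conditions: Ph2CCl2 (1.2 equiv), neat, 170 °C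
Reagents that add atoms: dichlorodiphenylmethane ClC(Cl)(c1ccccc1)c1ccccc1
Why: Double substitution of the gem-dichloride by the catechol gives the diphenylmethylene ketal, a catechol protecting group that has no acidic hydrogen, holds the oxygen back from the future biaryl axis and is cleaved by hydrogenolysis.

Step 6
Reactants: 9 5-chloro-2,2-diphenyl-1,3-benzodioxole
Product: 12 (5-chloro-2,2-diphenyl-1,3-benzodioxol-4-yl)boronic acid, via aryllithium 10 (not isolated), via lithium aryl(triisopropoxy)borate 11 (not isolated)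
Conditions: LiN(iPr)2 (1.2 equiv), B(OiPr)3 (1.5 equiv, present from the start), THF, −78 °C; then 1 M HCl, 0 °C
Reagents that add atoms: triisopropyl borate CC(C)OB(OC(C)C)OC(C)C; water O
Why: Directed ortho-lithiation at C4–H, the most acidic ring hydrogen because it lies between the dioxole oxygen and chlorine, with in-situ borate trapping at −78 °C so that the ortho-chloro aryllithium cannot lose LiCl to an aryne; acidic work-up hydrolyses the borate.

Step 7
Reactants: 7 5,7-bis(benzyloxy)-2-[3,4-bis(benzyloxy)phenyl]-8-iodo-4H-chromen-4-one; 12 (5-chloro-2,2-diphenyl-1,3-benzodioxol-4-yl)boronic acid (1.5 equiv)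
Product: 13 5,7-bis(benzyloxy)-2-[3,4-bis(benzyloxy)phenyl]-8-(5-chloro-2,2-diphenyl-1,3-benzodioxol-4-yl)-4H-chromen-4-one
Conditions: Pd(OAc)2 (5 mol %), SPhos (10 mol %), K3PO4, toluene/H2O (10:1), 70 °C
Reagents that add atoms: none
Why: Suzuki–Miyaura coupling with a bulky electron-rich biarylphosphine, which promotes reductive elimination to tetra-ortho-substituted biaryls, while oxidative addition at the carbon–iodine bond of 7 is far faster than at the hindered, electron-rich aryl chloride, which should survive.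

Step 8
Reactants: 13 5,7-bis(benzyloxy)-2-[3,4-bis(benzyloxy)phenyl]-8-(5-chloro-2,2-diphenyl-1,3-benzodioxol-4-yl)-4H-chromen-4-one
Product: 14 5,7-bis(benzyloxy)-2-[3,4-bis(benzyloxy)phenyl]-8-[2,2-diphenyl-5-(4,4,5,5-tetramethyl-1,3,2-dioxaborolan-2-yl)-1,3-benzodioxol-4-yl]-4H-chromen-4-one
Conditions: B2pin2 (2 equiv), Pd2(dba)3 (2.5 mol %), XPhos (10 mol %), KOAc, 1,4-dioxane, 100 °C
Reagents that add atoms: bis(pinacolato)diboron CC1(C)OB(OC1(C)C)B1OC(C)(C)C(C)(C)O1
Why: Miyaura borylation of an aryl chloride by zerovalent palladium with XPhos, a system established for ortho-substituted chlorides, with acetate as a base too weak to trigger Suzuki homocoupling.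

Step 9
Reactants: 14 5,7-bis(benzyloxy)-2-[3,4-bis(benzyloxy)phenyl]-8-[2,2-diphenyl-5-(4,4,5,5-tetramethyl-1,3,2-dioxaborolan-2-yl)-1,3-benzodioxol-4-yl]-4H-chromen-4-one; 4 5,7-bis(benzyloxy)-4H-chromen-4-one (2.5 equiv)
Product: 15 (2S)-5,7-bis(benzyloxy)-2-{4-[5,7-bis(benzyloxy)-2-(3,4-bis(benzyloxy)phenyl)-4-oxo-4H-chromen-8-yl]-2,2-diphenyl-1,3-benzodioxol-5-yl}-2,3-dihydro-4H-chromen-4-one
Conditions: [RhCl(C2H4)2]2 (2.5 mol %), (S)-MeO-F12-BIPHEP [(S)-2,2'-bis[bis(3,4,5-trifluorophenyl)phosphino]-6,6'-dimethoxy-1,1'-biphenyl] (5.5 mol %), KOH (0.2 equiv), toluene/H2O (10:1), 40 °C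
Reagents that add atoms: none
Why: A hydroxo-rhodium bisphosphine complex (monovalent rhodium) transmetalates with the hydroxide-activated pinacol boronate 14, the aryl–rhodium species adds across C2=C3 of chromone 4 to give an oxa-π-allyl rhodium enolate, and water protonates it to release 15 and return the rhodium hydroxide. The closest known reaction type is the Hayashi–Miyaura asymmetric 1,4-addition of arylboron reagents to chromones, the established catalytic entry to enantioenriched flavanones. No ring is closed; the flat pyranone ring of 4 is dearomatised and becomes the stereogenic ring C. The C2 stereocentre is set by the chiral pocket of the (S)-biaryl bisphosphine, which, by analogy with (S)-BINAP additions to 2-cyclohexenone, should deliver the aryl group to the Re face of C2 (O1 > C3 > H) and so give (2S); the antipodal ligand is equally available should the sense prove reversed. The step needs chemoselectivity for the unsubstituted C2–H acceptor of 4 over the flavone enone inside 14, secured because that C2''=C3'' bond is β,β-disubstituted and aryl-conjugated, and it needs insertion to outrun protodeboronation, which excess 4 and the electron-poor, fast-inserting ligand should favour. Flavone ring A has no hydrogen ortho to the biaryl axis, so a 1,4-rhodium shift cannot divert the aryl–rhodium intermediate, and the small amount of aqueous base at 40 °C limits retro-oxa-Michael opening of 15.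

Step 10
Reactants: 15 (2S)-5,7-bis(benzyloxy)-2-{4-[5,7-bis(benzyloxy)-2-(3,4-bis(benzyloxy)phenyl)-4-oxo-4H-chromen-8-yl]-2,2-diphenyl-1,3-benzodioxol-5-yl}-2,3-dihydro-4H-chromen-4-one
Product: 16 (2S)-2-{2-[2-(3,4-dihydroxyphenyl)-5,7-dihydroxy-4-oxo-4H-chromen-8-yl]-3,4-dihydroxyphenyl}-5,7-dihydroxy-2,3-dihydro-4H-chromen-4-one
Conditions: H2 (1 atm), Pd(OH)2/C, THF/MeOH (1:1), rt
Reagents that add atoms: none
Why: Hydrogenolysis over palladium should cleave the six O-benzyl ethers and the diphenylmethylene ketal in one neutral operation that does not epimerise C2, the flavone enone and the hindered benzylic C2–O1 bond reacting more slowly, so the reaction is stopped at full deprotection.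

**Compound list**

1 | 1-(2,4,6-trihydroxyphenyl)ethanone | CC(=O)c1c(O)cc(O)cc1O | starting material
2 | 1-[2,4-bis(benzyloxy)-6-hydroxyphenyl]ethanone | CC(=O)c1c(O)cc(OCc2ccccc2)cc1OCc1ccccc1 | intermediate
3 | (E)-1-[2,4-bis(benzyloxy)-6-hydroxyphenyl]-3-(dimethylamino)prop-2-en-1-one | CN(C)/C=C/C(=O)c1c(O)cc(OCc2ccccc2)cc1OCc1ccccc1 | intermediate
4 | 5,7-bis(benzyloxy)-4H-chromen-4-one | O=c1ccoc2cc(OCc3ccccc3)cc(OCc3ccccc3)c12 | intermediate
5 | luteolin | O=c1cc(-c2ccc(O)c(O)c2)oc2cc(O)cc(O)c12 | starting material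
6 | 5,7-bis(benzyloxy)-2-[3,4-bis(benzyloxy)phenyl]-4H-chromen-4-one | O=c1cc(-c2ccc(OCc3ccccc3)c(OCc3ccccc3)c2)oc2cc(OCc3ccccc3)cc(OCc3ccccc3)c12 | intermediate
7 | 5,7-bis(benzyloxy)-2-[3,4-bis(benzyloxy)phenyl]-8-iodo-4H-chromen-4-one | O=c1cc(-c2ccc(OCc3ccccc3)c(OCc3ccccc3)c2)oc2c(I)c(OCc3ccccc3)cc(OCc3ccccc3)c12 | intermediate
8 | 4-chlorobenzene-1,2-diol | Oc1ccc(Cl)cc1O | starting material
9 | 5-chloro-2,2-diphenyl-1,3-benzodioxole | Clc1ccc2c(c1)OC(c1ccccc1)(c1ccccc1)O2 | intermediate
10 | (5-chloro-2,2-diphenyl-1,3-benzodioxol-4-yl)lithium | [Li]c1c(Cl)ccc2c1OC(c1ccccc1)(c1ccccc1)O2 | intermediate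
11 | lithium (5-chloro-2,2-diphenyl-1,3-benzodioxol-4-yl)tri(propan-2-yloxy)borate | [Li+].CC(C)O[B-](OC(C)C)(OC(C)C)c1c(Cl)ccc2c1OC(c1ccccc1)(c1ccccc1)O2 | intermediate
12 | (5-chloro-2,2-diphenyl-1,3-benzodioxol-4-yl)boronic acid | OB(O)c1c(Cl)ccc2c1OC(c1ccccc1)(c1ccccc1)O2 | intermediate
13 | 5,7-bis(benzyloxy)-2-[3,4-bis(benzyloxy)phenyl]-8-(5-chloro-2,2-diphenyl-1,3-benzodioxol-4-yl)-4H-chromen-4-one | O=c1cc(-c2ccc(OCc3ccccc3)c(OCc3ccccc3)c2)oc2c(-c3c(Cl)ccc4c3OC(c3ccccc3)(c3ccccc3)O4)c(OCc3ccccc3)cc(OCc3ccccc3)c12 | intermediate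
14 | 5,7-bis(benzyloxy)-2-[3,4-bis(benzyloxy)phenyl]-8-[2,2-diphenyl-5-(4,4,5,5-tetramethyl-1,3,2-dioxaborolan-2-yl)-1,3-benzodioxol-4-yl]-4H-chromen-4-one | O=c1cc(-c2ccc(OCc3ccccc3)c(OCc3ccccc3)c2)oc2c(-c3c(B4OC(C)(C)C(C)(C)O4)ccc4c3OC(c3ccccc3)(c3ccccc3)O4)c(OCc3ccccc3)cc(OCc3ccccc3)c12 | intermediate
15 | (2S)-5,7-bis(benzyloxy)-2-{4-[5,7-bis(benzyloxy)-2-(3,4-bis(benzyloxy)phenyl)-4-oxo-4H-chromen-8-yl]-2,2-diphenyl-1,3-benzodioxol-5-yl}-2,3-dihydro-4H-chromen-4-one | O=C1C[C@@H](c2ccc3c(c2-c2c(OCc4ccccc4)cc(OCc4ccccc4)c4c(=O)cc(-c5ccc(OCc6ccccc6)c(OCc6ccccc6)c5)oc24)OC(c2ccccc2)(c2ccccc2)O3)Oc2cc(OCc3ccccc3)cc(OCc3ccccc3)c21 | intermediate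
16 | (2S)-2-{2-[2-(3,4-dihydroxyphenyl)-5,7-dihydroxy-4-oxo-4H-chromen-8-yl]-3,4-dihydroxyphenyl}-5,7-dihydroxy-2,3-dihydro-4H-chromen-4-one | O=C1C[C@@H](c2ccc(O)c(O)c2-c2c(O)cc(O)c3c(=O)cc(-c4ccc(O)c(O)c4)oc23)Oc2cc(O)cc(O)c21 | target

**Summary**

Total step count: 10. Longest linear sequence: 6 steps (5 → 6 → 7 → 13 → 14 → 15 → 16; the branch from 8 is equally long).

Steps most likely to fail:

1. Step 9. Transmetalation and insertion of the ortho-hindered aryl group may be so slow that protodeboronation of 14 takes over, or ring C of 15 may open under base and lose enantiopurity. The fallback reverses the order of the two couplings so that the 1,4-arylation runs on a small nucleophile. It sets out from 12. Condensation with 1,8-diaminonaphthalene (toluene, reflux) masks the boron as 2-(5-chloro-2,2-diphenyl-1,3-benzodioxol-4-yl)-2,3-dihydro-1H-naphtho[1,8-de][1,3,2]diazaborinine F1. Borylation of its chloride under the step 8 conditions gives 2-[2,2-diphenyl-5-(4,4,5,5-tetramethyl-1,3,2-dioxaborolan-2-yl)-1,3-benzodioxol-4-yl]-2,3-dihydro-1H-naphtho[1,8-de][1,3,2]diazaborinine F2. Only its pinacol boronate transmetalates in the rhodium-catalysed addition to 4 (step 9 conditions), which should give (2S)-5,7-bis(benzyloxy)-2-[4-(1H-naphtho[1,8-de][1,3,2]diazaborinin-2(3H)-yl)-2,2-diphenyl-1,3-benzodioxol-5-yl]-2,3-dihydro-4H-chromen-4-one F3. Aqueous H2SO4 in THF unmasks {5-[(2S)-5,7-bis(benzyloxy)-4-oxo-3,4-dihydro-2H-chromen-2-yl]-2,2-diphenyl-1,3-benzodioxol-4-yl}boronic acid F4. Suzuki coupling of F4 with iodide 7 (Pd(OAc)2/SPhos, K3PO4, toluene, 70 °C) comes back to the route at 15.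

2. Step 7. Reductive elimination at the tetra-ortho-substituted axis may be slow, with protodeboronation of the 2,6-disubstituted boronic acid 12 and oxidative addition at an aryl chloride competing. The fallback replaces the boron nucleophile and aqueous base by an anhydrous Negishi coupling. It sets out from 9: lithiation as in step 6 (LiN(iPr)2, THF, −78 °C) and addition of ZnCl2 gives chloro(5-chloro-2,2-diphenyl-1,3-benzodioxol-4-yl)zinc F5, which is coupled without isolation with iodide 7 (Pd2(dba)3, RuPhos, THF/NMP, 60 °C) and comes back to the route at 13.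

3. Step 10. Over-reduction may occur (hydrogenolytic opening of ring C at the benzylic C2–O1 bond or saturation of the flavone C2''=C3'' bond), or the reaction may stall at partly protected stages. The fallback sets out from 15 and replaces hydrogenolysis by Lewis-acid cleavage with a cation scavenger (BCl3, pentamethylbenzene, CH2Cl2, −78 °C to 0 °C, aqueous work-up), which should remove the benzyl ethers and the ketal without reducing conditions and comes back to the route at 16; no further compound arises (F0).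

**Further compounds**

F1 | step 9 | 2-(5-chloro-2,2-diphenyl-1,3-benzodioxol-4-yl)-2,3-dihydro-1H-naphtho[1,8-de][1,3,2]diazaborinine | Clc1ccc2c(c1B1Nc3cccc4cccc(N1)c34)OC(c1ccccc1)(c1ccccc1)O2
F2 | step 9 | 2-[2,2-diphenyl-5-(4,4,5,5-tetramethyl-1,3,2-dioxaborolan-2-yl)-1,3-benzodioxol-4-yl]-2,3-dihydro-1H-naphtho[1,8-de][1,3,2]diazaborinine | CC1(C)OB(OC1(C)C)c1ccc2c(c1B1Nc3cccc4cccc(N1)c34)OC(c1ccccc1)(c1ccccc1)O2
F3 | step 9 | (2S)-5,7-bis(benzyloxy)-2-[4-(1H-naphtho[1,8-de][1,3,2]diazaborinin-2(3H)-yl)-2,2-diphenyl-1,3-benzodioxol-5-yl]-2,3-dihydro-4H-chromen-4-one | O=C1C[C@@H](c2ccc3c(c2B2Nc4cccc5cccc(N2)c45)OC(c2ccccc2)(c2ccccc2)O3)Oc2cc(OCc3ccccc3)cc(OCc3ccccc3)c21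
F4 | step 9 | {5-[(2S)-5,7-bis(benzyloxy)-4-oxo-3,4-dihydro-2H-chromen-2-yl]-2,2-diphenyl-1,3-benzodioxol-4-yl}boronic acid | O=C1C[C@@H](c2ccc3c(c2B(O)O)OC(c2ccccc2)(c2ccccc2)O3)Oc2cc(OCc3ccccc3)cc(OCc3ccccc3)c21
F5 | step 7 | chloro(5-chloro-2,2-diphenyl-1,3-benzodioxol-4-yl)zinc | Cl[Zn]c1c(Cl)ccc2c1OC(c1ccccc1)(c1ccccc1)O2
F0 | step 10 | none | none
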